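The numbers in the tables were generated by integration with made-up constants; noise was put on by code.

At early times the runs can be set against one another by their first readings.

| flask | Q | J | time |
|---|---|---|---|
| Tuesday's | 1.00 M | 1.50 M |  |
| Thursday's | 0.400 M | 0.900 M |  |
| Friday's | 1.00 M | 0.750 M |  |
| Wednesday's | 1.00 M | 1.50 M | 78 min |

- Tuesday's run (time / min: [L] / M): 6.5: 0.172; 13: 0.278; 20: 0.358; 26: 0.404; 32: 0.417; 39: 0.439
- Thursday's run (time / min: [L] / M): 6.5: 0.051; 13: 0.079; 20: 0.112; 26: 0.128; 32: 0.133; 39: 0.153
- Friday's run (time / min: [L] / M): 6.5: 0.067; 13: 0.132; 20: 0.172; 26: 0.198; 32: 0.224; 39: 0.246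

(readings scatter by 0.005 M)

- the power of [Q] that the first rate follows, about the charge of the Tuesday's run; measure it at two percent of Q made into L (one fixed amount of L, the same in the runs compared)
- the power of [J] that the first rate follows, about the charge of the Tuesday's run; measure it at two percent of Q made into L
- L in the Wednesday's run at 78 min, as a share of the Q charged

- Overall: Q + J -> L.
- Constant volume, constant temperature.
- What is held in complexes is read along with the free species.
- An order is taken over about fifteen percent of the charge, up and down.

The Tuesday's run looks odd at first. Its first 6.5 min made 0.172 M of L and its last 7.00 min made 0.0220 M, yet at one Q and one J per L the last reading leaves 0.561 M of Q and 1.06 M of J.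

Logarithms put a size on this. The Friday's run has the Tuesday's Q and half its J, and its first reading is lower by 0.409 powers of ten for 0.301 in J. Powers of ten of rate lost per power of ten of J give the order in J, 1.36. The Thursday's first reading lies 0.528 powers of ten below the Tuesday's. The lower J accounts for 0.302 of that, and the remainder, over 0.398 in Q, gives an order in Q of 0.568. Both are rough readings.

With these orders, the lower Q and J at the Tuesday's last reading cost 0.347 powers of ten, while the mean rate fell by 0.925. The fall is larger than that cost, so the drop in Q and J at these orders does not account for it. The Wednesday's run repeats the Tuesday's charge, and the estimate here simply takes its L at the Tuesday's last reading, about 43.9%.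

The forecast differs, giving 0.5 in Q, 1.5 in J and 48%. Its ground for the last figure: “All three runs fit a plateau with L/(QJ)≈0.85, meaning reversibility or strong product inhibition”.

The flask gives 0.74 in Q, 1.3 in J and 41.8% for the Wednesday's run, from this scheme:

    2 J ⇌ J2, settled at all times (0.9110 M⁻¹)
    Q + J2 → L + J (0.1704 M⁻¹ min⁻¹)
    Q + J ⇌ QJ, settled at all times (0.9220 M⁻¹)
    L + J → E (0.03096 M⁻¹ min⁻¹)

The Wednesday's share at its later time is lower than the Tuesday's last reading, and the loss of L with J to E moves the readings by 14 as a root mean square, in units of their scatter. The carried order is used once more on the Thursday's run. Its rate at the fixed amount of L lies 0.618 powers of ten below the Tuesday's, the carried order puts 0.302 of that on the lower J, and the rest, over 0.398 in Q, gives a mean power of Q of 0.794.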